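The route rests on disconnecting the butenolide ring (O6–C6–C7=C11–C12, germacrane numbering) between the lactone carbonyl carbon C12 and the α-carbon C11. The feature exploited is that C11 carries the oxygenated carbon C13: C11 and C13 are carried as the central and terminal carbons of an exocyclic allene on C7 of the ten-membered carbocycle, beside the free C6 hydroxyl. A PdCl2-catalysed chlorocyclocarbonylation unites this 2,3-allenol, carbon monoxide (C12) and chloride in one operation, forming O6–C12 and C12–C11, fixing the C7=C11 alkene and functionalising C13. The allenol comes from a chromium-mediated propargyl-to-allenyl closure (C6–C7) of the ten-membered ring.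

Key step: step 13

Remark on labels: germacrane numbering is used throughout, also for acyclic precursors. C1 is the free carbinol carbon, C2/C3 the methylenes, C4 (methyl C15) and C5 the epoxide carbons, C6 the lactone O-bearing carbon, C7 the ring-fusion carbon, C8 the tiglate-bearing carbon, C9=C10 the Z alkene (methyl C14 on C10), C11 the lactone α-carbon, C12 the lactone carbonyl and C13 the hydroxymethyl carbon.

Remark on descriptors: the spatial arrangement at C6 is the same from compound 19 to the target; its descriptor is R while C4=C5 is an alkene and S once the epoxide is present.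

Assumption: 4-methoxybenzyl propargyl ether 8 is taken as purchasable (otherwise one step from propargyl alcohol). The antipodes of the ProPhenol ligand (step 4) and of the sulfonamide ligand (step 6) are chosen for the sense of induction that gives 8S and 1R; this sense is not asserted here and is to be confirmed on the first intermediate.

Step 1
Reactants: 1 geranyl acetate
Product: 3 (2E)-3-methyl-6-oxohex-2-en-1-yl acetate, via secondary ozonide 2 (not isolated)
Conditions: O3 (1 equiv), CH2Cl2, −78 °C; then Me2S, −78 °C to rt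
Reagents that add atoms: ozone, O=[O+][O-]
Why: Chemoselective ozonolysis with reductive work-up; the electron-rich isopropylidene alkene reacts much faster than the acetate-deactivated allylic alkene, so the E-configured C4=C5 alkene is kept.

Step 2
Reactants: 4 but-2-yn-1-ol
Product: 6 (2Z)-3-iodobut-2-en-1-ol, via cyclic sodium alkenylalanate 5 (not isolated)
Conditions: NaAlH2(OCH2CH2OMe)2 (Red-Al), THF, 0 °C to rt; then I2, THF, −78 °C to 0 °C
Reagents that add atoms: iodine, II
Why: Alkoxide-directed trans-hydroalumination of the propargylic alcohol places aluminium on the distal carbon cis to the carbinol carbon, and iodinolysis with retention should give only the Z iodide.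

Step 3
Reactants: 6 (2Z)-3-iodobut-2-en-1-ol
Product: 7 (2Z)-3-iodobut-2-enal
Conditions: MnO2, CH2Cl2, rt, dark
Reagents that add atoms: none
Why: Manganese dioxide oxidation of an allylic alcohol is neutral and should keep the Z geometry of the sensitive β-iodo enal, which is used at once.

Step 4
Reactants: 7 (2Z)-3-iodobut-2-enal; 8 4-methoxybenzyl propargyl ether
Product: 10 (4S,5Z)-6-iodo-1-[(4-methoxybenzyl)oxy]hept-5-en-2-yn-4-ol, via methylzinc acetylide 9 (not isolated)
Conditions: 8, Me2Zn, ProPhenol ligand (20 mol %), Ph3P=O (40 mol %), toluene, 0 °C; then 7, 0–4 °C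
Reagents that add atoms: none
Why: Zinc/ProPhenol-catalysed asymmetric alkynylation of an enal adds the alkynylzinc 1,2 to one aldehyde face under catalyst control, which sets C8 as S and leaves the vinyl iodide untouched.

Step 5
Reactants: 10 propargylic alcohol
Product: 11 triethylsilyl ether of 10 (8-OTES)
Conditions: TESCl, imidazole, CH2Cl2, 0 °C
Reagents that add atoms: chlorotriethylsilane, CC[Si](Cl)(CC)CC
Why: Standard silylation; the silyloxy group is a poor leaving group, which is needed when a propargylchromium species is later made at C13.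

Step 6
Reactants: 11 vinyl iodide; 3 (2E)-3-methyl-6-oxohex-2-en-1-yl acetate
Product: 12 (2E,6R,7Z,9S)-6-hydroxy-12-[(4-methoxybenzyl)oxy]-3,7-dimethyl-9-[(triethylsilyl)oxy]dodeca-2,7-dien-10-yn-1-yl acetate (dodecane C1–C12 = germacrane C6, C5, C4, C3, C2, C1, C10, C9, C8, C7, C11, C13)
Conditions: CrCl2, NiCl2 (cat.), chiral oxazoline sulfonamide ligand, Et3N, THF, rt
Reagents that add atoms: none
Why: Asymmetric Nozaki–Hiyama–Kishi coupling; the alkenylchromium species forms with retention of the Z geometry and adds only to the aldehyde (acetate, silyl ether and alkyne are inert), and the ligand on chromium selects the aldehyde face to set C1 as R.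

Step 7
Reactants: 12 allylic alcohol
Product: 13 tert-butyldimethylsilyl ether of 12 (1-OTBS)
Conditions: TBSOTf, 2,6-lutidine, CH2Cl2, −78 °C
Reagents that add atoms: tert-butyldimethylsilyl triflate, CC(C)(C)[Si](C)(C)OS(=O)(=O)C(F)(F)F
Why: Silylation of the hindered secondary allylic alcohol with the silyl triflate at low temperature; this group is to outlast the triethylsilyl ether on O8.

Step 8
Reactants: 13 acetate
Product: 14 (2E,6R,7Z,9S)-6-[(tert-butyldimethylsilyl)oxy]-12-[(4-methoxybenzyl)oxy]-3,7-dimethyl-9-[(triethylsilyl)oxy]dodeca-2,7-dien-10-yn-1-ol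
Conditions: K2CO3 (cat.), MeOH, 0 °C
Reagents that add atoms: none
Why: Base-catalysed transesterification removes the primary acetate while the secondary silyl ethers and the benzyl-type ether are stable.

Step 9
Reactants: 14 allylic alcohol
Product: 15 (2E,6R,7Z,9S)-6-[(tert-butyldimethylsilyl)oxy]-12-[(4-methoxybenzyl)oxy]-3,7-dimethyl-9-[(triethylsilyl)oxy]dodeca-2,7-dien-10-ynal
Conditions: MnO2, CH2Cl2, rt
Reagents that add atoms: none
Why: Allylic oxidation with manganese dioxide gives the (E)-enal (C6 aldehyde) without touching the protected secondary carbinols.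

Step 10
Reactants: 15 PMB ether
Product: 16 (2E,6R,7Z,9S)-6-[(tert-butyldimethylsilyl)oxy]-12-hydroxy-3,7-dimethyl-9-[(triethylsilyl)oxy]dodeca-2,7-dien-10-ynal
Conditions: DDQ, CH2Cl2/pH 7 buffer, 0 °C
Reagents that add atoms: none
Why: Oxidative cleavage of the 4-methoxybenzyl ether (hydride abstraction, hydrolysis of the oxocarbenium ion) under buffered conditions frees only O13.

Step 11
Reactants: 16 propargylic alcohol
Product: 18 (2E,6R,7Z,9S)-12-bromo-6-[(tert-butyldimethylsilyl)oxy]-3,7-dimethyl-9-[(triethylsilyl)oxy]dodeca-2,7-dien-10-ynal, via propargylic mesylate 17 (not isolated)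
Conditions: MsCl, Et3N, THF, −30 °C; then LiBr, 0 °C
Reagents that add atoms: methanesulfonyl chloride, CS(=O)(=O)Cl (mesyl group of 17 only); lithium bromide, [Li+].[Br-]
Why: Mesylation followed by SN2 displacement with bromide (Finkelstein type) avoids phosphine/CBr4 reagents that would attack the enal.

Step 12
Reactants: 18 bromo enal
Product: 19 (1R,4E,6R,8S,9Z)-1-[(tert-butyldimethylsilyl)oxy]-4,10-dimethyl-8-[(triethylsilyl)oxy]-7-vinylidenecyclodeca-4,9-dien-6-ol (macrocyclic 2,3-allenol)
Conditions: CrCl2 (excess), THF, rt, slow addition of 18 (final ca. 2 mM)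
Reagents that add atoms: none
Why: Intramolecular chromium-mediated Barbier reaction (Nozaki–Hiyama type) in which the propargylchromium species formed at C13 adds 1,2 to the enal in the SE2' sense through C7, closing the ten-membered ring at C6–C7 and leaving the exocyclic allene; with the chromium-bound aldehyde oxygen and the C8 silyloxy group both in outward, pseudo-equatorial positions the closure should give the 6,8-cis carbinol.

Step 13
Reactants: 19 macrocyclic allenol
Product: 20 (1R,4E,6R,8S,9Z)-1-[(tert-butyldimethylsilyl)oxy]-13-chloro-8-[(triethylsilyl)oxy]germacra-4,7(11),9-trien-12,6-olide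
Conditions: PdCl2 (10 mol %), CuCl2 (4 equiv), CO (1 atm), propylene oxide, THF, rt
Reagents that add atoms: carbon monoxide, [C-]#[O+]; copper dichloride, Cl[Cu]Cl
Why: The free O6–H, CO and divalent palladium form an alkoxycarbonylpalladium chloride, which adds across the terminal C11=C13 π bond of the allene with the acyl carbon C12 bonding to the central carbon C11 (the ring-closing C12–C11 bond) to give a π-allylpalladium unit over C7–C11–C13; chloride is then delivered to the primary terminus C13 and CuCl2 returns palladium to the divalent state (a sequence that begins with chloropalladation of the allene and ends with lactonisation would converge on the same product). The closest known reaction is the PdCl2/CuCl2 chlorocyclocarbonylation of 2-substituted 2,3-allenols to 3-chloromethyl-2(5H)-furanones. The five-membered lactone closes in the 5-exo-trig mode with respect to the C11=C13 bond, with bond formation at the central allene carbon. No stereocentre is created: C6 is untouched and the geometry of the C7=C11 alkene is fixed by the ring, so the 6,8-cis relation from step 12 is carried over. The step needs chemoselection for O6 (O1 and O8 are silylated), acyl delivery to the central carbon (enforced by the five-membered ring and the π-allyl intermediate) and chloride capture at C13 and not at C7 (primary terminus, conjugated tetrasubstituted butenolide as the product). Propylene oxide takes up the HCl released so that the silyl ethers and the allylic C6–O bond should survive.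

Step 14
Reactants: 20 chloromethyl butenolide
Product: 21 (1R,4E,6R,8S,9Z)-1-[(tert-butyldimethylsilyl)oxy]-13-chloro-8-hydroxygermacra-4,7(11),9-trien-12,6-olide
Conditions: PPTS (cat.), MeOH/CH2Cl2, 0 °C
Reagents that add atoms: none
Why: Acid-catalysed methanolysis cleaves the secondary triethylsilyl ether far faster than the tert-butyldimethylsilyl ether, and the allylic chloride and butenolide are stable to these conditions.

Step 15
Reactants: 21 C8 alcohol; 22 tigloyl chloride
Product: 23 (1R,4E,6R,8S,9Z)-1-[(tert-butyldimethylsilyl)oxy]-13-chloro-8-[(E)-2-methylbut-2-enoyloxy]germacra-4,7(11),9-trien-12,6-olide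
Conditions: pyridine, DMAP (cat.), CH2Cl2, 0 °C to rt
Reagents that add atoms: none
Why: DMAP-catalysed acylation; O8 is trans to C12 on the tetrasubstituted alkene so translactonisation cannot occur, and with the weak base pyridine O-alkylation by the cis chloromethyl group (which would give a strained 5,5-system with a fusion alkene) should not compete.

Step 16
Reactants: 23 tiglate
Product: 24 (1R,4R,5R,6S,8S,9Z)-1-[(tert-butyldimethylsilyl)oxy]-13-chloro-4,5-epoxy-8-[(E)-2-methylbut-2-enoyloxy]germacra-7(11),9-dien-12,6-olide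
Conditions: mCPBA, CH2Cl2, 0 °C
Reagents that add atoms: 3-chloroperoxybenzoic acid, OOC(=O)c1cccc(Cl)c1
Why: Prilezhaev epoxidation; C4=C5 is the only electron-rich, accessible alkene (C9=C10 lies between two oxygenated carbons, the other alkenes are conjugated to carbonyls), and peripheral attack on the conformer in which H6 eclipses the C4 methyl (allylic 1,3-strain) delivers oxygen to the face syn to O6, which should give the (4R,5R) trans-epoxide.

Step 17
Reactants: 24 epoxy chloride
Product: 26 (1R,4R,5R,6S,8S,9Z)-1-[(tert-butyldimethylsilyl)oxy]-4,5-epoxy-13-hydroxy-8-[(E)-2-methylbut-2-enoyloxy]germacra-7(11),9-dien-12,6-olide, via C13 formate 25 (not isolated)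
Conditions: HCO2Cs, DMF, rt; then MeOH, NaHCO3 (cat.), 0 °C
Reagents that add atoms: caesium formate, [Cs+].[O-]C=O
Why: SN2 displacement of the activated primary allylic chloride by formate (SN2' is blocked at the fully substituted C7) followed by mild methanolysis of the formate, which is far more labile than the tiglate and the lactone.

Step 18
Reactants: 26 silyl ether
Product: 27 target, (1R,4R,5R,6S,8S,9Z)-4,5-epoxy-1,13-dihydroxy-8-[(E)-2-methylbut-2-enoyloxy]germacra-7(11),9-dien-12,6-olide
Conditions: HF·pyridine, pyridine, THF, 0 °C to rt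
Reagents that add atoms: none
Why: Buffered fluoride cleavage of the remaining silyl ether should leave the epoxide, both esters and the lactone intact.

Compound list
1 | geranyl acetate, (2E)-3,7-dimethylocta-2,6-dien-1-yl acetate | CC(C)=CCC/C(C)=C/COC(C)=O | starting material
2 | secondary ozonide (1,2,4-trioxolane) of the isopropylidene alkene of 1 | CC1(C)OOC(CC/C(C)=C/COC(C)=O)O1 | intermediate (not isolated)
3 | (2E)-3-methyl-6-oxohex-2-en-1-yl acetate | O=CCC/C(C)=C/COC(C)=O | intermediate
4 | but-2-yn-1-ol | CC#CCO | starting material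
5 | cyclic sodium alkenylalanate (2,5-dihydro-1,2-oxaaluminole, Al on the methyl-bearing carbon) | CC1=CCO[Al-]1(OCCOC)OCCOC.[Na+] | intermediate (not isolated)
6 | (2Z)-3-iodobut-2-en-1-ol | C/C(I)=C/CO | intermediate
7 | (2Z)-3-iodobut-2-enal | C/C(I)=C/C=O | intermediate
8 | 4-methoxybenzyl propargyl ether | C#CCOCc1ccc(OC)cc1 | starting material
9 | methylzinc acetylide of 8 | C[Zn]C#CCOCc1ccc(OC)cc1 | intermediate (not isolated)
10 | (4S,5Z)-6-iodo-1-[(4-methoxybenzyl)oxy]hept-5-en-2-yn-4-ol | O[C@H](C#CCOCc1ccc(OC)cc1)/C=C(/C)I | intermediate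
11 | triethylsilyl ether of 10 | CC[Si](CC)(CC)O[C@H](C#CCOCc1ccc(OC)cc1)/C=C(/C)I | intermediate
12 | (2E,6R,7Z,9S)-6-hydroxy-12-[(4-methoxybenzyl)oxy]-3,7-dimethyl-9-[(triethylsilyl)oxy]dodeca-2,7-dien-10-yn-1-yl acetate | CC[Si](CC)(CC)O[C@H](C#CCOCc1ccc(OC)cc1)/C=C(/C)[C@H](O)CC/C(C)=C/COC(C)=O | intermediate
13 | 6-O-tert-butyldimethylsilyl ether of 12 | CC[Si](CC)(CC)O[C@H](C#CCOCc1ccc(OC)cc1)/C=C(/C)[C@H](O[Si](C)(C)C(C)(C)C)CC/C(C)=C/COC(C)=O | intermediate
14 | (2E,6R,7Z,9S)-6-[(tert-butyldimethylsilyl)oxy]-12-[(4-methoxybenzyl)oxy]-3,7-dimethyl-9-[(triethylsilyl)oxy]dodeca-2,7-dien-10-yn-1-ol | CC[Si](CC)(CC)O[C@H](C#CCOCc1ccc(OC)cc1)/C=C(/C)[C@H](O[Si](C)(C)C(C)(C)C)CC/C(C)=C/CO | intermediate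
15 | (2E,6R,7Z,9S)-6-[(tert-butyldimethylsilyl)oxy]-12-[(4-methoxybenzyl)oxy]-3,7-dimethyl-9-[(triethylsilyl)oxy]dodeca-2,7-dien-10-ynal | CC[Si](CC)(CC)O[C@H](C#CCOCc1ccc(OC)cc1)/C=C(/C)[C@H](O[Si](C)(C)C(C)(C)C)CC/C(C)=C/C=O | intermediate
16 | (2E,6R,7Z,9S)-6-[(tert-butyldimethylsilyl)oxy]-12-hydroxy-3,7-dimethyl-9-[(triethylsilyl)oxy]dodeca-2,7-dien-10-ynal | CC[Si](CC)(CC)O[C@H](C#CCO)/C=C(/C)[C@H](O[Si](C)(C)C(C)(C)C)CC/C(C)=C/C=O | intermediate
17 | 12-O-methanesulfonate of 16 | CC[Si](CC)(CC)O[C@H](C#CCOS(C)(=O)=O)/C=C(/C)[C@H](O[Si](C)(C)C(C)(C)C)CC/C(C)=C/C=O | intermediate (not isolated)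
18 | (2E,6R,7Z,9S)-12-bromo-6-[(tert-butyldimethylsilyl)oxy]-3,7-dimethyl-9-[(triethylsilyl)oxy]dodeca-2,7-dien-10-ynal | CC[Si](CC)(CC)O[C@H](C#CCBr)/C=C(/C)[C@H](O[Si](C)(C)C(C)(C)C)CC/C(C)=C/C=O | intermediate
19 | (1R,4E,6R,8S,9Z)-1-[(tert-butyldimethylsilyl)oxy]-4,10-dimethyl-8-[(triethylsilyl)oxy]-7-vinylidenecyclodeca-4,9-dien-6-ol | CC[Si](CC)(CC)O[C@H]1/C=C(/C)[C@H](O[Si](C)(C)C(C)(C)C)CC/C(C)=C/[C@@H](O)C1=C=C | intermediate
20 | (1R,4E,6R,8S,9Z)-1-[(tert-butyldimethylsilyl)oxy]-13-chloro-8-[(triethylsilyl)oxy]germacra-4,7(11),9-trien-12,6-olide | CC[Si](CC)(CC)O[C@H]1/C=C(/C)[C@H](O[Si](C)(C)C(C)(C)C)CC/C(C)=C/[C@H]2OC(=O)C(CCl)=C12 | intermediate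
21 | (1R,4E,6R,8S,9Z)-1-[(tert-butyldimethylsilyl)oxy]-13-chloro-8-hydroxygermacra-4,7(11),9-trien-12,6-olide | O[C@H]1/C=C(/C)[C@H](O[Si](C)(C)C(C)(C)C)CC/C(C)=C/[C@H]2OC(=O)C(CCl)=C12 | intermediate
22 | tigloyl chloride, (E)-2-methylbut-2-enoyl chloride | C/C=C(\C)C(=O)Cl | starting material
23 | (1R,4E,6R,8S,9Z)-1-[(tert-butyldimethylsilyl)oxy]-13-chloro-8-[(E)-2-methylbut-2-enoyloxy]germacra-4,7(11),9-trien-12,6-olide | C/C=C(\C)C(=O)O[C@H]1/C=C(/C)[C@H](O[Si](C)(C)C(C)(C)C)CC/C(C)=C/[C@H]2OC(=O)C(CCl)=C12 | intermediate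
24 | (1R,4R,5R,6S,8S,9Z)-1-[(tert-butyldimethylsilyl)oxy]-13-chloro-4,5-epoxy-8-[(E)-2-methylbut-2-enoyloxy]germacra-7(11),9-dien-12,6-olide | C/C=C(\C)C(=O)O[C@H]1/C=C(/C)[C@H](O[Si](C)(C)C(C)(C)C)CC[C@@]2(C)O[C@@H]2[C@H]2OC(=O)C(CCl)=C12 | intermediate
25 | 13-formate of 26 | C/C=C(\C)C(=O)O[C@H]1/C=C(/C)[C@H](O[Si](C)(C)C(C)(C)C)CC[C@@]2(C)O[C@@H]2[C@H]2OC(=O)C(COC=O)=C12 | intermediate (not isolated)
26 | (1R,4R,5R,6S,8S,9Z)-1-[(tert-butyldimethylsilyl)oxy]-4,5-epoxy-13-hydroxy-8-[(E)-2-methylbut-2-enoyloxy]germacra-7(11),9-dien-12,6-olide | C/C=C(\C)C(=O)O[C@H]1/C=C(/C)[C@H](O[Si](C)(C)C(C)(C)C)CC[C@@]2(C)O[C@@H]2[C@H]2OC(=O)C(CO)=C12 | intermediate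
27 | (1R,4R,5R,6S,8S,9Z)-4,5-epoxy-1,13-dihydroxy-8-[(E)-2-methylbut-2-enoyloxy]germacra-7(11),9-dien-12,6-olide | C/C=C(\C)C(=O)O[C@H]1/C=C(/C)[C@H](O)CC[C@@]2(C)O[C@@H]2[C@H]2OC(=O)C(CO)=C12 | target

Total step count: 18. Longest linear sequence: 17 steps (steps 2 to 18, from but-2-yn-1-ol 4).

Steps most likely to fail

Step 12 (ring closure to the allenol). What may go wrong is attack of the propargylchromium species on the wrong face of the chromium-bound enal, so that the 6-epimer predominates. Intermolecular coupling at practical concentrations and 1,4-loss of the C8 silyloxy group from the allenylchromium tautomer are lesser risks. The fallback corrects the stereocentre instead of controlling it in the ring closure. Starting from 18, the same closure is run and the 6-epi allenol F1 is taken into a Mitsunobu inversion (4-nitrobenzoic acid, PPh3, DIAD, toluene, 0 °C) to give the inverted 4-nitrobenzoate F2. Methanolysis (K2CO3, MeOH, 0 °C) then returns the route at 19.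

Step 16 (late epoxidation). What may go wrong is poor discrimination between the C4=C5 and C9=C10 alkenes, or delivery of oxygen to the inner face of C4=C5, which would give the 4,5-diastereomer. The fallback moves the epoxidation ahead of the lactone and lets the free C6 hydroxyl direct it. Starting from 19, VO(acac)2 (cat.) and t-BuOOH in CH2Cl2 at 0 °C should give the epoxy allenol F3, because the vanadate ester of O6 delivers oxygen to the alkene face it sits on and the allene reacts more slowly. The chlorocyclocarbonylation of step 13 (with propylene oxide) then gives the epoxy chloro lactone F4. HF·pyridine/pyridine removes the triethylsilyl group to give the C8 alcohol F5, and acylation with 22 as in step 15 returns the route at 24.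

Step 6 (reagent-controlled coupling). What may go wrong is insufficient facial control at C1, since the remote C8 centre gives no help, or slow coupling of the hindered trisubstituted iodide under ligand-modified conditions. The fallback sets C1 by reduction instead of by addition. Starting from 11 and 3, a ligand-free coupling (CrCl2, NiCl2 cat., DMSO, rt) gives the C1-epimeric alcohols F6. Dess–Martin periodinane (NaHCO3, CH2Cl2, 0 °C) gives the (Z)-enone F7. Reduction with the (S)-Me-CBS oxazaborolidine and BH3·SMe2 at −40 °C, with the alkenyl group as the large substituent, should set 1R and returns the route at 12.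

Further compounds
F1 | step 12 | (1R,4E,6S,8S,9Z)-1-[(tert-butyldimethylsilyl)oxy]-4,10-dimethyl-8-[(triethylsilyl)oxy]-7-vinylidenecyclodeca-4,9-dien-6-ol (6-epimer of 19) | CC[Si](CC)(CC)O[C@H]1/C=C(/C)[C@H](O[Si](C)(C)C(C)(C)C)CC/C(C)=C/[C@H](O)C1=C=C
F2 | step 12 | 6-O-(4-nitrobenzoate) of 19 | CC[Si](CC)(CC)O[C@H]1/C=C(/C)[C@H](O[Si](C)(C)C(C)(C)C)CC/C(C)=C/[C@@H](OC(=O)c2ccc(cc2)[N+](=O)[O-])C1=C=C
F3 | step 16 | (1R,4R,5R,6S,8S,9Z)-1-[(tert-butyldimethylsilyl)oxy]-4,5-epoxy-4,10-dimethyl-8-[(triethylsilyl)oxy]-7-vinylidenecyclodec-9-en-6-ol | CC[Si](CC)(CC)O[C@H]1/C=C(/C)[C@H](O[Si](C)(C)C(C)(C)C)CC[C@@]2(C)O[C@@H]2[C@@H](O)C1=C=C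
F4 | step 16 | (1R,4R,5R,6S,8S,9Z)-1-[(tert-butyldimethylsilyl)oxy]-13-chloro-4,5-epoxy-8-[(triethylsilyl)oxy]germacra-7(11),9-dien-12,6-olide | CC[Si](CC)(CC)O[C@H]1/C=C(/C)[C@H](O[Si](C)(C)C(C)(C)C)CC[C@@]2(C)O[C@@H]2[C@H]2OC(=O)C(CCl)=C12
F5 | step 16 | (1R,4R,5R,6S,8S,9Z)-1-[(tert-butyldimethylsilyl)oxy]-13-chloro-4,5-epoxy-8-hydroxygermacra-7(11),9-dien-12,6-olide | O[C@H]1/C=C(/C)[C@H](O[Si](C)(C)C(C)(C)C)CC[C@@]2(C)O[C@@H]2[C@H]2OC(=O)C(CCl)=C12
F6 | step 6 | C1-epimeric mixture of 12 (dodecane C6 unassigned) | CC[Si](CC)(CC)O[C@H](C#CCOCc1ccc(OC)cc1)/C=C(/C)C(O)CC/C(C)=C/COC(C)=O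
F7 | step 6 | (2E,7Z,9S)-12-[(4-methoxybenzyl)oxy]-3,7-dimethyl-6-oxo-9-[(triethylsilyl)oxy]dodeca-2,7-dien-10-yn-1-yl acetate | CC[Si](CC)(CC)O[C@H](C#CCOCc1ccc(OC)cc1)/C=C(/C)C(=O)CC/C(C)=C/COC(C)=O
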